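(The constants used here are those of an exercise; no experiment stands behind them.)

The gas phase, held constant, feeds a solution of starting material. Dissolved gas adds to starting material to give target, target turns into isomer of the product, and dissolved gas also passes into a dormant form (a resting state of the gas). Each of these steps runs both ways. Amounts below are fractions of the charge.

starting material 0.010 M; gas phase 2.1 mM (held); time 10 d

    gas phase ⇌ dissolved gas, rate k1*(csat - [dissolved gas]) (k1 = 4.73 × 10⁻⁴ min⁻¹, csat = 2.1 mM)
    dissolved gas ⇌ dormant form (K2 = 4.6, k2 = 6.35 × 10⁻⁴ min⁻¹)
    target ⇌ isomer of the product (K3 = 1.64, k3 = 2.87 × 10⁻⁴ min⁻¹)
    starting material + dissolved gas ⇌ target (K4 = 636 L mol⁻¹, k4 = 0.167 L mol⁻¹ min⁻¹)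

1. how much target there is at 10 d, in percent of the starting material charged
2. the change that raises the amount of target at 10 d, in percent of the starting material charged most ("none" if none brings more than 2 percentage points) (maple / alder / none)
3. amount of target at 10 d, in percent of the starting material charged, after alder

- maple: doubling the transfer coefficient of step 1, all else as stated
- alder: doubling the saturation concentration of gas phase, all else as stated

1. Apply the bench rule: gas held means solution saturated, so read the equilibrium. Let b be 636 L mol⁻¹ times the dissolved gas. Starting material, target and isomer then stand as 1 : b : 1.64 b. Saturation gives b = 1.34, so target is 29.5 % and target plus isomer 77.9 %.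

2. Find the border of that rule. Count the gas the flask must take up: the saturation amount, 4.6 times that in dormant form, and the gas bound in target and isomer. This load is 196 %. The feed into an empty solution is 0.143 d⁻¹. Load over feed is 13.7 d, the fill time. Run time over fill time is 0.732, below 1, so the bench rule does not reach this flask.

3. Correct it. The feed falls as the solution fills. Let the other forms follow the dissolved gas, so that its share of saturation climbs as 1 − exp(−time / fill time), here 51.9 %. Multiply b by that share and return to the ratios: target is 24.5 %.

4. Compare the changes. Maple doubles the feed on the same load, so the fill time becomes 6.83 d. Alder doubles feed and saturation, and the load grows too, so the fill time becomes 11.3 d. Alder gives 30.5 %, and the best change is alder.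

The forecast gives 23.5 %, alder as best, and 31.2 % after it, on the ground that “Gas uptake limits the reaction, while the dormant form steals gas”. Its numbers differ from mine; the choice is the same.

The simulation gives 23.4 %, and alder as best, with a gain of 8.7 percentage points against 4.6 points for maple, and 32.1 % after alder.

In this flask the run time is shorter than the fill time: at 10.0 d dissolved gas stands at 50.3 % of saturation and, each step taken net, is still made 1.10 times faster than it is used up. The neighbour flask charged with 0.025 M has a larger load on the same feed, so its reckoned fill time is 21.8 d, longer than the first, and the same ratios give target 21.4 %. The simulation of that neighbour gives 16.8 %, less than this reckoning.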